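The 3,7-dioxabicyclo[3.3.0]octane core (ring A: C1, C2, O3, C4, C5 with the syringyl group on C2; ring B: C5, C6, O7, C8, C1 with the trimethoxyphenyl group on C6) hides a 1,3-diol (O3–C4–C5–C6–O7), a formaldehyde-level carbon (C8) and a styrene (C1=C2). The route rests on the C1–C8 disconnection: an isomeric 4-aryl-5-styryl-1,3-dioxane, made by an Evans syn-aldol, is opened by Me3SiOTf to an oxocarbenium ion on O7; Prins attack of C1 on C8 closes ring B, and capture of the C2 benzylic cation by O3 closes ring A, setting C1 and C2 in one operation.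

Key step: step 6

Remark: the target descriptors correspond to (1S,2R,5S,6R), i.e. cis ring fusion with both aryl groups on the convex (exo) face; compounds 1, 2, 5 and 8 are taken as commercially available.

Step 1
Reactants: 1 4-(benzyloxy)-3,5-dimethoxybenzaldehyde; 2 (2-carboxyethyl)triphenylphosphonium bromide
Product: 4 (E)-4-[4-(benzyloxy)-3,5-dimethoxyphenyl]but-3-enoic acid, via phosphonium ylide 3 (not isolated)
Conditions: NaN(SiMe3)2 (2.2 equiv), THF, −78 °C to rt; aq. HCl work-up; recrystallisation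
Reagents that add atoms: none
Why: Wittig olefination with the carboxylate-bearing ylide should give the (E)-4-arylbut-3-enoic acid from an aromatic aldehyde, and conjugation with the aryl ring keeps the double bond in the β,γ-position.

Step 2
Reactants: 4 (E)-4-[4-(benzyloxy)-3,5-dimethoxyphenyl]but-3-enoic acid; 5 (R)-4-benzyl-1,3-oxazolidin-2-one
Product: 7 (4R)-4-benzyl-3-[(3E)-4-[4-(benzyloxy)-3,5-dimethoxyphenyl]but-3-enoyl]-1,3-oxazolidin-2-one, via mixed pivalic anhydride 6 (not isolated)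
Conditions: t-BuCOCl, Et3N, THF, −20 °C; then LiCl, 5, −20 °C to rt
Reagents that add atoms: none
Why: N-acylation of the oxazolidinone through the mixed pivalic anhydride under LiCl/Et3N conditions is mild enough to leave the aryl-conjugated E-alkene in place, and no stereocenter is formed.

Step 3
Reactants: 7 (4R)-4-benzyl-3-[(3E)-4-[4-(benzyloxy)-3,5-dimethoxyphenyl]but-3-enoyl]-1,3-oxazolidin-2-one; 8 3,4,5-trimethoxybenzaldehyde
Product: 10 (4R)-4-benzyl-3-[(2R,3E)-4-[4-(benzyloxy)-3,5-dimethoxyphenyl]-2-[(R)-hydroxy(3,4,5-trimethoxyphenyl)methyl]but-3-enoyl]-1,3-oxazolidin-2-one, via Z-dibutylboron enolate 9 (not isolated)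
Conditions: n-Bu2BOTf, i-Pr2NEt, CH2Cl2, −78 to 0 °C; then 8, −78 to 0 °C; pH 7 buffer, MeOH, H2O2, 0 °C
Reagents that add atoms: none
Why: Evans syn-aldol reaction in which the Z-boron enolate reacts at its α-carbon through a Zimmerman–Traxler chair on the face opposite the benzyl group of the (R)-auxiliary, setting both new stereocenters (the future C5 and C6) in the syn (2R, carbinol R) sense.

Step 4
Reactants: 10 (4R)-4-benzyl-3-[(2R,3E)-4-[4-(benzyloxy)-3,5-dimethoxyphenyl]-2-[(R)-hydroxy(3,4,5-trimethoxyphenyl)methyl]but-3-enoyl]-1,3-oxazolidin-2-one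
Product: 11 (1R,2S)-2-[(E)-2-[4-(benzyloxy)-3,5-dimethoxyphenyl]ethenyl]-1-(3,4,5-trimethoxyphenyl)propane-1,3-diol
Conditions: LiBH4, H2O (1 equiv), Et2O/THF, 0 °C
Reagents that add atoms: none
Why: Reductive cleavage of the imide with LiBH4 should give the primary alcohol and return the auxiliary without touching the two stereocenters, the styrene or the benzyl ether.

Step 5
Reactants: 11 (1R,2S)-2-[(E)-2-[4-(benzyloxy)-3,5-dimethoxyphenyl]ethenyl]-1-(3,4,5-trimethoxyphenyl)propane-1,3-diol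
Product: 12 (4R,5S)-5-[(E)-2-[4-(benzyloxy)-3,5-dimethoxyphenyl]ethenyl]-4-(3,4,5-trimethoxyphenyl)-1,3-dioxane
Conditions: NaH (2.2 equiv), CH2Br2, DMF, 0 °C to rt
Reagents that add atoms: dibromomethane, BrCBr
Why: Double Williamson alkylation of the 1,3-diol dialkoxide with dibromomethane closes the six-membered formal (4,5-cis) under basic conditions that cannot ionise the benzylic alcohol, and no stereocenter is affected.

Step 6
Reactants: 12 (4R,5S)-5-[(E)-2-[4-(benzyloxy)-3,5-dimethoxyphenyl]ethenyl]-4-(3,4,5-trimethoxyphenyl)-1,3-dioxane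
Product: 15 (1S,2R,5S,6R)-2-[4-(benzyloxy)-3,5-dimethoxyphenyl]-6-(3,4,5-trimethoxyphenyl)-3,7-dioxabicyclo[3.3.0]octane, via oxocarbenium triflate 13 (not isolated), via benzylic cation triflate 14 (not isolated)
Conditions: Me3SiOTf (0.2 equiv), 2,6-di-tert-butyl-4-methylpyridine (0.1 equiv), CH2Cl2, −78 to −40 °C; Et3N quench
Reagents that add atoms: none
Why: Me3SiOTf silylates the less hindered primary acetal oxygen (O3 in target numbering), the formal opens to the oxocarbenium ion 13 with the methylene on the benzylic oxygen O7, the styrene attacks it through the carbon that becomes C1 (bond C1–C8) to give the benzylic cation 14, and the silylated O3 captures C2 with return of Me3SiOTf. The closest known reaction type is the acetal-initiated Prins cyclisation with internal oxygen termination (Prins bicyclisation). Ring B closes 5-exo-trig with respect to the styrene (the C=O+ unit lies inside the forming ring), and ring A closes by five-membered C–O bond formation at the exocyclic benzylic cation. C1 is controlled by C5, because only the cis-fused arrangement lets O3 reach C2 while bond formation on the other alkene face has no internal trap and should revert by retro-Prins fragmentation; C2 is controlled by the E-alkene geometry, since anti addition of C8 and O3 across it, like capture of the cation in its less hindered conformation, places the aryl group on the convex face. The step needs the methylene to stay on O7 and not on O3, which the preference of the silyl electrophile for the unhindered primary oxygen should secure (the same sense as acyl chloride cleavage of 4-substituted 1,3-dioxanes), and it needs attack by the proximal alkene carbon, which the trioxygenated aryl group secures by stabilising the cation at C2.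

Step 7
Reactants: 15 (1S,2R,5S,6R)-2-[4-(benzyloxy)-3,5-dimethoxyphenyl]-6-(3,4,5-trimethoxyphenyl)-3,7-dioxabicyclo[3.3.0]octane
Product: 16 4-[(1S,2R,5S,6R)-6-(3,4,5-trimethoxyphenyl)-3,7-dioxabicyclo[3.3.0]octan-2-yl]-2,6-dimethoxyphenol
Conditions: H2 (1 atm), Pd/C (10 wt% Pd), EtOAc, rt, stopped at full conversion
Reagents that add atoms: none
Why: Hydrogenolysis of the aryl benzyl ether over Pd/C should be much faster than cleavage of the ring benzylic C–O bonds in ethyl acetate, so the phenol is freed without change at any stereocenter.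

Compound list

1 | 4-(benzyloxy)-3,5-dimethoxybenzaldehyde | COc1cc(C=O)cc(OC)c1OCc1ccccc1 | starting material
2 | (2-carboxyethyl)triphenylphosphonium bromide | OC(=O)CC[P+](c1ccccc1)(c1ccccc1)c1ccccc1.[Br-] | starting material
3 | sodium 3-(triphenylphosphoranylidene)propanoate (ylide, not isolated) | [Na+].[O-]C(=O)CC=P(c1ccccc1)(c1ccccc1)c1ccccc1 | intermediate
4 | (E)-4-[4-(benzyloxy)-3,5-dimethoxyphenyl]but-3-enoic acid | OC(=O)C/C=C/c1cc(OC)c(OCc2ccccc2)c(OC)c1 | intermediate
5 | (R)-4-benzyl-1,3-oxazolidin-2-one | O=C1N[C@H](Cc2ccccc2)CO1 | starting material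
6 | (E)-4-[4-(benzyloxy)-3,5-dimethoxyphenyl]but-3-enoic pivalic anhydride (not isolated) | CC(C)(C)C(=O)OC(=O)C/C=C/c1cc(OC)c(OCc2ccccc2)c(OC)c1 | intermediate
7 | (4R)-4-benzyl-3-[(3E)-4-[4-(benzyloxy)-3,5-dimethoxyphenyl]but-3-enoyl]-1,3-oxazolidin-2-one | O=C(C/C=C/c1cc(OC)c(OCc2ccccc2)c(OC)c1)N1C(=O)OC[C@H]1Cc1ccccc1 | intermediate
8 | 3,4,5-trimethoxybenzaldehyde | COc1cc(C=O)cc(OC)c1OC | starting material
9 | (Z)-dibutylboron enolate of 7 (not isolated) | CCCCB(CCCC)O/C(=C\C=C\c1cc(OC)c(OCc2ccccc2)c(OC)c1)N1C(=O)OC[C@H]1Cc1ccccc1 | intermediate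
10 | (4R)-4-benzyl-3-[(2R,3E)-4-[4-(benzyloxy)-3,5-dimethoxyphenyl]-2-[(R)-hydroxy(3,4,5-trimethoxyphenyl)methyl]but-3-enoyl]-1,3-oxazolidin-2-one | O=C([C@H](/C=C/c1cc(OC)c(OCc2ccccc2)c(OC)c1)[C@@H](O)c1cc(OC)c(OC)c(OC)c1)N1C(=O)OC[C@H]1Cc1ccccc1 | intermediate
11 | (1R,2S)-2-[(E)-2-[4-(benzyloxy)-3,5-dimethoxyphenyl]ethenyl]-1-(3,4,5-trimethoxyphenyl)propane-1,3-diol | OC[C@@H]([C@@H](O)c1cc(OC)c(OC)c(OC)c1)/C=C/c1cc(OC)c(OCc2ccccc2)c(OC)c1 | intermediate
12 | (4R,5S)-5-[(E)-2-[4-(benzyloxy)-3,5-dimethoxyphenyl]ethenyl]-4-(3,4,5-trimethoxyphenyl)-1,3-dioxane (4,5-cis) | C1OC[C@@H]([C@@H](O1)c2cc(OC)c(OC)c(OC)c2)/C=C/c2cc(OC)c(OCc3ccccc3)c(OC)c2 | intermediate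
13 | methylidene{(1R,2S,3E)-4-[4-(benzyloxy)-3,5-dimethoxyphenyl]-1-(3,4,5-trimethoxyphenyl)-2-[(trimethylsilyloxy)methyl]but-3-en-1-yl}oxonium triflate (not isolated) | C=[O+][C@@H](c1cc(OC)c(OC)c(OC)c1)[C@H](CO[Si](C)(C)C)/C=C/c1cc(OC)c(OCc2ccccc2)c(OC)c1.[O-]S(=O)(=O)C(F)(F)F | intermediate
14 | [4-(benzyloxy)-3,5-dimethoxyphenyl]{(3S,4S,5R)-5-(3,4,5-trimethoxyphenyl)-4-[(trimethylsilyloxy)methyl]oxolan-3-yl}methylium triflate (not isolated) | C1O[C@@H](c2cc(OC)c(OC)c(OC)c2)[C@H](CO[Si](C)(C)C)[C@@H]1[CH+]c1cc(OC)c(OCc2ccccc2)c(OC)c1.[O-]S(=O)(=O)C(F)(F)F | intermediate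
15 | (1S,2R,5S,6R)-2-[4-(benzyloxy)-3,5-dimethoxyphenyl]-6-(3,4,5-trimethoxyphenyl)-3,7-dioxabicyclo[3.3.0]octane | COc1cc([C@@H]2OC[C@@H]3[C@H]2CO[C@H]3c2cc(OC)c(OC)c(OC)c2)cc(OC)c1OCc1ccccc1 | intermediate
16 | 4-[(1S,2R,5S,6R)-6-(3,4,5-trimethoxyphenyl)-3,7-dioxabicyclo[3.3.0]octan-2-yl]-2,6-dimethoxyphenol (CID 53356312) | COc1cc([C@@H]2OC[C@@H]3[C@H]2CO[C@H]3c2cc(OC)c(OC)c(OC)c2)cc(OC)c1O | target

Total step count: 7. Longest linear sequence: 7 steps (1 to 16).

Steps most likely to fail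

Step 6 (key step). The formal may ionise in the other sense, keeping the methylene on the primary oxygen so that the rings close through the wrong oxygen. The oxocarbenium ion may also drain into a 2-oxonia-Cope rearrangement, the benzylic cation may be captured by the trimethoxyphenyl ring (Friedel–Crafts), or C–C bond formation may occur on the alkene face that cannot close ring A. Fallback, setting out from 10 and returning at 15: the carbon that becomes C4 is kept at the acid level, so that only one ionisation sense exists and the terminating nucleophile is a carboxylate. Cleavage of the auxiliary with LiOH/H2O2 (THF/H2O, 0 °C) would give the hydroxy acid F1. Acetalisation with paraformaldehyde under mild acid (camphorsulfonic acid, CH2Cl2, molecular sieves) would give the 1,3-dioxan-4-one F2. Me3SiOTf (CH2Cl2, −78 °C) expels the carboxylate, and Prins closure followed by lactonisation would give the bicyclic lactone F3. Reduction with i-Bu2AlH (CH2Cl2, −78 °C) would give the lactol F4, and Et3SiH/BF3·OEt2 (CH2Cl2, −78 °C) would reduce it to 15.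

Step 3. The doubly activated α-position gives an extended dienolate that may react through its γ-carbon, and the aldolate may equilibrate by retro-aldol cleavage with loss of syn selectivity. Fallback, setting out from 5, 8 and 1 and returning at 10: the aryl-alkene part is introduced after the aldol step. Acylation of 5 with but-3-enoic acid (t-BuCOCl, Et3N, LiCl) would give the but-3-enoyl imide F5. Its n-Bu2BOTf/i-Pr2NEt aldol reaction with 8 would give the α-vinyl syn-aldol adduct F6. Methylenation of 1 (Ph3PCH3Br, KOt-Bu, THF) would give the styrene F7. Cross-metathesis of F6 with F7 (second-generation Hoveyda–Grubbs catalyst, CH2Cl2, 40 °C) should then give 10 as the E-alkene.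

Step 5. Intermolecular alkylation to oligomeric formals may outrun closure of the 4,5-cis-disubstituted ring. Fallback, setting out from 11 and returning at 15, bypassing 12: the two oxygens are differentiated in an open-chain mixed acetal. Silylation of the primary hydroxyl (t-BuMe2SiCl, imidazole, CH2Cl2, 0 °C) would give the primary silyl ether F8. Reaction with MeOCH2Cl/i-Pr2NEt would give the methoxymethyl ether F9. Me3SiOTf (CH2Cl2, −78 °C) then ionises the methoxymethyl group on O7, and the same Prins closure, terminated by the silyl ether oxygen, should give 15.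

Further compounds

F1 | step 6 | (2R,3E)-4-[4-(benzyloxy)-3,5-dimethoxyphenyl]-2-[(R)-hydroxy(3,4,5-trimethoxyphenyl)methyl]but-3-enoic acid | OC(=O)[C@H](/C=C/c1cc(OC)c(OCc2ccccc2)c(OC)c1)[C@@H](O)c1cc(OC)c(OC)c(OC)c1
F2 | step 6 | (5R,6R)-5-[(E)-2-[4-(benzyloxy)-3,5-dimethoxyphenyl]ethenyl]-6-(3,4,5-trimethoxyphenyl)-1,3-dioxan-4-one | O=C1OCO[C@@H](c2cc(OC)c(OC)c(OC)c2)[C@H]1/C=C/c1cc(OC)c(OCc2ccccc2)c(OC)c1
F3 | step 6 | (1R,4R,5S,8R)-4-[4-(benzyloxy)-3,5-dimethoxyphenyl]-8-(3,4,5-trimethoxyphenyl)-3,7-dioxabicyclo[3.3.0]octan-2-one | COc1cc([C@@H]2OC(=O)[C@@H]3[C@H]2CO[C@H]3c2cc(OC)c(OC)c(OC)c2)cc(OC)c1OCc1ccccc1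
F4 | step 6 | (1R,4R,5S,8R)-4-[4-(benzyloxy)-3,5-dimethoxyphenyl]-8-(3,4,5-trimethoxyphenyl)-3,7-dioxabicyclo[3.3.0]octan-2-ol (anomeric mixture) | COc1cc([C@@H]2OC(O)[C@@H]3[C@H]2CO[C@H]3c2cc(OC)c(OC)c(OC)c2)cc(OC)c1OCc1ccccc1
F5 | step 3 | (4R)-4-benzyl-3-(but-3-enoyl)-1,3-oxazolidin-2-one | C=CCC(=O)N1C(=O)OC[C@H]1Cc1ccccc1
F6 | step 3 | (4R)-4-benzyl-3-[(2R)-2-[(R)-hydroxy(3,4,5-trimethoxyphenyl)methyl]but-3-enoyl]-1,3-oxazolidin-2-one | O=C([C@H](C=C)[C@@H](O)c1cc(OC)c(OC)c(OC)c1)N1C(=O)OC[C@H]1Cc1ccccc1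
F7 | step 3 | 2-(benzyloxy)-5-ethenyl-1,3-dimethoxybenzene | C=Cc1cc(OC)c(OCc2ccccc2)c(OC)c1
F8 | step 5 | (1R,2S,3E)-4-[4-(benzyloxy)-3,5-dimethoxyphenyl]-2-{[(tert-butyldimethylsilyl)oxy]methyl}-1-(3,4,5-trimethoxyphenyl)but-3-en-1-ol | CC(C)(C)[Si](C)(C)OC[C@@H]([C@@H](O)c1cc(OC)c(OC)c(OC)c1)/C=C/c1cc(OC)c(OCc2ccccc2)c(OC)c1
F9 | step 5 | tert-butyl{[(2S,3E)-4-[4-(benzyloxy)-3,5-dimethoxyphenyl]-2-[(R)-(methoxymethoxy)(3,4,5-trimethoxyphenyl)methyl]but-3-en-1-yl]oxy}dimethylsilane | COCO[C@@H](c1cc(OC)c(OC)c(OC)c1)[C@H](CO[Si](C)(C)C(C)(C)C)/C=C/c1cc(OC)c(OCc2ccccc2)c(OC)c1
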